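**Retrosynthetic overview**
- Numbering: acid C1, C2‑Me, dioxane carbons C3–C6, linker C7–C8, carbocycle C9–C18. C1–C8 with their two methyl branches have the geraniol branching pattern. The fully substituted peroxy carbon C6 is treated as the inverted tertiary carbon of a (6R,7R)‑6,7‑epoxy alcohol.
- Endgame: the C1 acid comes from the primary alcohol. The C7–C8 single bond comes from diimide reduction of a C7=C8 alkene. That alkene comes from Wittig union of a C7 dioxane aldehyde with the C8 allylic ylide of the cis‑fused hexahydronaphthalene.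
- 1,2‑Dioxane (C3, C4, C5, C6, O, O): closed by 6‑exo attack of a C3 hydroperoxide on C6 of the epoxide. The 7,8‑diol left behind is cut with periodate to the C7 aldehyde.
- C2/C3: syn‑aldol on the C3 aldehyde from geranyl acetate, then SN2 inversion at C3 by a ketal‑masked hydroperoxide. This is done before the epoxidation, so that neither a free C3–OH nor a base ever meets the epoxy alcohol.
- Carbocycle: ring A (C12–C17) is the ring of (S)‑limonene, and C11–C12 is made cis to C17 by a suprafacial Claisen shift. Ring B is closed at C9–C18. Ring order: A (chiral pool), B (step 18); the dioxane (step 11) is built in the other branch.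

Key step: step 11

Remark on the chemistry: the alpha carbon (C9) of beta‑keto ester 27 is enolisable and becomes sp2 in step 19, so it is left undefined; diene 33 is drawn E, and any Z isomer converges in step 24.

**Route**

Step 1
Reactants: 1 geranyl acetate
Product: 2 (2E)-3-methyl-6-oxohex-2-en-1-yl acetate (C3–C8 aldehyde)
Conditions: O3 (1 equiv), CH2Cl2–MeOH, −78 °C; then Me2S, −78 °C → rt
Reagents that add atoms: ozone, [O-][O+]=O
Why: Chemoselective ozonolysis with reductive work-up; the allylic acetate inductively deactivates the 2,3-alkene, so one equivalent of ozone should cut only the more electron-rich isopropylidene bond, and no stereocentre is involved.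

Step 2
Reactants: 3 (R)-4-benzyl-3-propionyl-1,3-oxazolidin-2-one; 2 aldehyde
Product: 5 syn-aldol adduct (4R)-4-benzyl-3-[(2R,3S,6E)-8-acetoxy-3-hydroxy-2,6-dimethyloct-6-enoyl]-1,3-oxazolidin-2-one, via Z-boron enolate 4 (not isolated)
Conditions: Bu2BOTf, Et3N, CH2Cl2, 0 °C; 2, −78 → 0 °C; pH 7 buffer, MeOH, 30% H2O2, 0 °C
Reagents that add atoms: dibutylboron triflate, CCCCB(CCCC)OS(=O)(=O)C(F)(F)F (its Bu2B group is carried in 4 only)
Why: Evans syn-aldol reaction; the Z-boron enolate reacts through a closed chair transition state on the enolate face left open by the benzyl group of the (R)-auxiliary, which should set (2R,3S), that is the final C2 configuration and a C3 carbinol that is inverted in step 8.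

Step 3
Reactants: 5 syn-aldol adduct
Product: 6 (2E,6S,7S)-6,8-dihydroxy-3,7-dimethyloct-2-en-1-yl acetate (C1,C3-diol)
Conditions: NaBH4, THF–H2O (4:1), 0 °C → rt
Reagents that add atoms: none
Why: Reductive removal of the auxiliary; borohydride attacks the activated exocyclic imide carbonyl while an alkyl acetate is inert to NaBH4 under these conditions, and no stereocentre is touched (C2 only changes its descriptor to S).

Step 4
Reactants: 6 C1,C3-diol
Product: 7 (2E,6S,7S)-8-[(tert-butyldimethylsilyl)oxy]-6-hydroxy-3,7-dimethyloct-2-en-1-yl acetate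
Conditions: TBSCl (1.05 equiv), imidazole, CH2Cl2, 0 °C
Reagents that add atoms: tert-butyldimethylsilyl chloride, CC(C)(C)[Si](C)(C)Cl
Why: Selective silylation; the bulky silyl chloride should react with the primary C1 hydroxyl much faster than with the secondary C3 hydroxyl.

Step 5
Reactants: 7 C1 silyl ether
Product: 8 (2E,6S,7S)-8-[(tert-butyldimethylsilyl)oxy]-6-(methylsulfonyloxy)-3,7-dimethyloct-2-en-1-yl acetate
Conditions: MsCl, Et3N, CH2Cl2, 0 °C
Reagents that add atoms: methanesulfonyl chloride, CS(=O)(=O)Cl
Why: Mesylation of the only free hydroxyl; the C3–O bond is not broken, so the (3S) configuration is kept.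

Step 6
Reactants: 8 mesylate acetate
Product: 9 (2E,6S,7S)-8-[(tert-butyldimethylsilyl)oxy]-1-hydroxy-3,7-dimethyloct-2-en-6-yl methanesulfonate
Conditions: K2CO3 (0.2 equiv), MeOH, 0 °C
Reagents that add atoms: none
Why: Base-catalysed transesterification frees the C8 allylic alcohol without touching the mesylate or the silyl ether; it is done now because the peroxy anion of step 8 would otherwise be consumed by acyl transfer from the acetate.

Step 7
Reactants: 10 2,3-dimethylbut-2-ene
Product: 11 2-methoxypropan-2-yl hydroperoxide
Conditions: O3, CH2Cl2–MeOH, −78 °C; concentrated cold and used as a solution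
Reagents that add atoms: ozone, [O-][O+]=O; methanol, CO
Why: Ozonolysis in a participating solvent; the carbonyl oxide released by cycloreversion of the primary ozonide is trapped by methanol as the alpha-methoxy hydroperoxide.

Step 8
Reactants: 9 C3 mesylate; 11 2-methoxypropan-2-yl hydroperoxide
Product: 12 (2E,6R,7S)-8-[(tert-butyldimethylsilyl)oxy]-6-[(2-methoxypropan-2-yl)peroxy]-3,7-dimethyloct-2-en-1-ol
Conditions: CsOH·H2O (1.5 equiv), 11 (2 equiv), DMF, 0 °C → rt
Reagents that add atoms: none
Why: SN2 displacement of a secondary sulfonate by a peroxy anion; this weakly basic alpha-effect nucleophile should substitute with clean inversion to give (3R), and the allylic hydroxyl stays a spectator because it is far less acidic than the hydroperoxide.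

Step 9
Reactants: 12 peroxyketal allylic alcohol
Product: 13 [(2R,3R)-3-{(3R,4S)-5-[(tert-butyldimethylsilyl)oxy]-3-[(2-methoxypropan-2-yl)peroxy]-4-methylpentyl}-3-methyloxiran-2-yl]methanol
Conditions: Ti(OiPr)4, D-(−)-diethyl tartrate, t-BuOOH (decane), 4 Å MS, CH2Cl2, −20 °C; Me2S, then aq Na2SO4 work-up (no Fe(II), no phosphine)
Reagents that add atoms: tert-butyl hydroperoxide, CC(C)(C)OO
Why: Sharpless asymmetric epoxidation; the sense is reagent-controlled, the D-(−)-tartrate giving the (6R,7R)-epoxide just as it gives the (2R,3R)-epoxide from geraniol, and the fully alkylated peroxyketal has no O–H with which to enter the titanium coordination sphere.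

Step 10
Reactants: 13 epoxy alcohol peroxyketal
Product: 14 [(2R,3R)-3-{(3R,4S)-5-[(tert-butyldimethylsilyl)oxy]-3-hydroperoxy-4-methylpentyl}-3-methyloxiran-2-yl]methanol
Conditions: AcOH–THF–H2O, 0 °C, short contact; used at once
Reagents that add atoms: none
Why: Acid hydrolysis of an acyclic peroxyketal, which should be much faster than loss of the primary silyl ether or hydrolysis of the epoxide; any early ring closure at this stage is productive.

Step 11
Reactants: 14 C3 hydroperoxy 6,7-epoxy alcohol
Product: 15 (1R)-1-[(3S,6R)-6-{(2S)-1-[(tert-butyldimethylsilyl)oxy]propan-2-yl}-3-methyl-1,2-dioxan-3-yl]ethane-1,2-diol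
Conditions: camphorsulfonic acid (0.1 equiv), CH2Cl2, 0 °C → rt
Reagents that add atoms: none
Why: The acid activates the oxirane oxygen, the C6–O bond lengthens because C6 is the tertiary terminus, and the terminal oxygen of the C3 hydroperoxide attacks C6 from the side opposite the departing oxygen, after which proton loss gives the dioxane and returns the acid. The closest known reaction type is the acid-promoted intramolecular opening of epoxides by hydroperoxides, the peroxide counterpart of the exo cyclisation of epoxy alcohols to cyclic ethers. The only ring closed, O–O–C6–C5–C4–C3, forms in a 6-exo-tet mode with the breaking C6–O bond outside the new ring. The one new stereocentre, C6, arises by inversion of the (6R)-oxirane carbon and therefore goes back to the tartrate of step 9, while C7 keeps its C–O bond and C2 and C3 are spectators. The step needs attack at C6 rather than C7 and a concerted rather than cationic opening: the tertiary-carbon bias and the six-exo over seven-endo preference point the same way, the oxygens on C7 and C8 disfavour a free C6 cation, and the tethered alpha-effect nucleophile should capture the loosened bond before rotation or hydride shift. Aprotic solvent, catalytic acid and low temperature should spare the silyl ether and the O–O bond and leave no external nucleophile to compete.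

Step 12
Reactants: 15 dioxane 7,8-diol
Product: 16 (3S,6R)-6-{(2S)-1-[(tert-butyldimethylsilyl)oxy]propan-2-yl}-3-methyl-1,2-dioxane-3-carbaldehyde (C7 aldehyde)
Conditions: NaIO4, THF–H2O, 0 °C → rt
Reagents that add atoms: none
Why: Periodate glycol cleavage (Malaprade reaction) removes C8 through the cyclic periodate ester; an oxidant does not harm the O–O bond, and C6 bears no hydrogen that could epimerise.

Step 13
Reactants: 17 (S)-(−)-limonene
Product: 19 (1R,2S,4S)-limonene 1,2-oxide (oxirane oxygen cis to the isopropenyl group), via bromohydrin 18 (not isolated)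
Conditions: NBS, acetone–H2O, 0 °C; then aq NaOH, 0 °C → rt
Reagents that add atoms: water, O; N-bromosuccinimide, O=C1CCC(=O)N1Br (bromine carried in 18 only)
Why: Bromohydrin formation and base closure; the more nucleophilic ring alkene takes up Br+ reversibly, and only the bromonium ion anti to the isopropenyl group can be opened by water at tertiary C1 in a trans-diaxial (Fürst–Plattner) manner, so the C1–O bond and hence the oxirane should end up cis to the isopropenyl group.

Step 14
Reactants: 19 limonene oxide
Product: 22 (1R,4S)-1-methyl-4-(prop-1-en-2-yl)cyclohex-2-en-1-ol, via hydroxy selenide 20 (not isolated), via selenoxide 21 (not isolated)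
Conditions: PhSeSePh, NaBH4, EtOH, rt → reflux; then THF, NaHCO3, 30% H2O2, 0 °C → rt
Reagents that add atoms: diphenyl diselenide, c1ccc(cc1)[Se][Se]c1ccccc1 (PhSe carried in 20 and 21 only); hydrogen peroxide, OO (oxygen carried in 21 only)
Why: Epoxide opening by selenolate followed by selenoxide syn-elimination; this oxide diastereomer is opened trans-diaxially at secondary C2, and elimination can only run towards C3 because C1 bears no hydrogen, so the C1–O configuration is retained.

Step 15
Reactants: 22 tertiary allylic alcohol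
Product: 24 2-[(1R,6S)-3-methyl-6-(prop-1-en-2-yl)cyclohex-2-en-1-yl]-N,N-dimethylacetamide, via ketene N,O-acetal 23 (not isolated)
Conditions: MeC(OMe)2NMe2 (excess), xylene, 140 °C, MeOH distilled off
Reagents that add atoms: N,N-dimethylacetamide dimethyl acetal, COC(C)(OC)N(C)C
Why: Eschenmoser–Claisen rearrangement under non-acidic conditions; the [3,3] shift is suprafacial, so the C11–C12 bond forms on the ring face that carried the C14–O bond, cis to the isopropenyl group on C17, which sets (12R) and places the ring alkene at C13=C14.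

Step 16
Reactants: 24 amide
Product: 25 1-[(1R,6S)-3-methyl-6-(prop-1-en-2-yl)cyclohex-2-en-1-yl]propan-2-one
Conditions: MeLi, Et2O, −78 → 0 °C; aq NH4Cl
Reagents that add atoms: methyllithium, [Li]C
Why: Organolithium addition to a tertiary amide; the lithium hemiaminal survives until work-up, so addition should stop at the methyl ketone.

Step 17
Reactants: 25 methyl ketone
Product: 26 methyl 4-[(1R,6S)-3-methyl-6-(prop-1-en-2-yl)cyclohex-2-en-1-yl]-3-oxobutanoate
Conditions: NaH, (MeO)2CO, THF, reflux; AcOH quench
Reagents that add atoms: dimethyl carbonate, COC(=O)OC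
Why: Claisen-type C-acylation; it is driven by deprotonation of the product and therefore ends on the methyl side of the ketone, and neither ring stereocentre is acidic.

Step 18
Reactants: 26 olefinic beta-keto ester
Product: 27 methyl (4aR,8aS)-1,1,6-trimethyl-3-oxo-1,2,3,4,4a,7,8,8a-octahydronaphthalene-2-carboxylate
Conditions: SnCl4 (1.2 equiv), CH2Cl2, −20 → 0 °C; aq NaHCO3
Reagents that add atoms: none
Why: Lewis-acid-promoted cation–olefin cyclisation of an olefinic beta-keto ester; the isopropenyl group should be protonated in preference to the ring alkene, as in Markovnikov additions to limonene, and the cis-disposed tin enolate should trap the tertiary C18 cation at C9 faster than proton loss, so the cis relationship already present fixes the cis ring fusion.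

Step 19
Reactants: 27 bicyclic beta-keto ester
Product: 28 methyl (4aR,8aS)-3-[(diethoxyphosphoryl)oxy]-1,1,6-trimethyl-1,4,4a,7,8,8a-hexahydronaphthalene-2-carboxylate
Conditions: NaH, THF, 0 °C; ClP(O)(OEt)2, 0 °C → rt
Reagents that add atoms: diethyl chlorophosphate, CCOP(=O)(Cl)OCC
Why: O-phosphorylation of the sodium enolate; the hard electrophile reacts at oxygen and the ring fixes the enol geometry.

Step 20
Reactants: 28 enol phosphate
Product: 29 methyl (4aR,8aS)-1,1,3,6-tetramethyl-1,4,4a,7,8,8a-hexahydronaphthalene-2-carboxylate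
Conditions: MeLi, CuI, Et2O, 0 °C; then 28, −78 → −20 °C
Reagents that add atoms: lithium dimethylcuprate, [Li+].C[Cu-]C (made from MeLi and CuI)
Why: Cuprate addition–elimination on a beta-phosphoryloxy enoate replaces the phosphate by methyl and fixes the tetrasubstituted C9=C10 alkene without any acid that could move it.

Step 21
Reactants: 29 enoate
Product: 30 [(4aR,8aS)-1,1,3,6-tetramethyl-1,4,4a,7,8,8a-hexahydronaphthalen-2-yl]methanol
Conditions: LiAlH4, Et2O, 0 °C → rt
Reagents that add atoms: none
Why: Hydride reduction of a hindered, twisted enoate should proceed by 1,2-addition to the allylic alcohol, as with beta-cyclogeranate esters.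

Step 22
Reactants: 30 allylic alcohol
Product: 31 {[(4aR,8aS)-1,1,3,6-tetramethyl-1,4,4a,7,8,8a-hexahydronaphthalen-2-yl]methyl}triphenylphosphonium bromide
Conditions: PPh3·HBr, MeOH, rt
Reagents that add atoms: triphenylphosphine hydrobromide, c1ccc(cc1)P(c1ccccc1)c1ccccc1.Br
Why: SN1-type phosphonium salt formation; the mildly acidic salt ionises the alcohol to a stabilised allyl cation, which the phosphine captures at its unhindered primary terminus, while the acid is too weak to move the ring-A alkene.

Step 23
Reactants: 31 phosphonium bromide; 16 C7 aldehyde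
Product: 33 (7E)-diene silyl ether (2S,3R,6S in chain numbering), via ylide 32 (not isolated)
Conditions: KHMDS (0.95 equiv relative to 31), THF, −78 → 0 °C; then 16, −78 °C → rt
Reagents that add atoms: none
Why: Wittig olefination; the aldehyde cannot enolise and is activated by its alpha oxygen, addition should outrun deprotonation at C3–H, no free phosphine or excess amide base meets the peroxide, and no stereocentre is created.

Step 24
Reactants: 33 diene
Product: 34 C7–C8 saturated silyl ether (2S,3R,6R in chain numbering)
Conditions: KO2CN=NCO2K (excess, in portions), AcOH, MeOH–CH2Cl2, 0 °C → rt, followed closely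
Reagents that add atoms: none
Why: Diimide reduction; the concerted syn transfer of H2 leaves O–O bonds alone and slows sharply with alkene substitution, so the disubstituted C7=C8 bond should react ahead of the trisubstituted C13=C14 and tetrasubstituted C9=C10 bonds.

Step 25
Reactants: 34 silyl ether
Product: 35 primary alcohol (2S,3R,6R in chain numbering)
Conditions: TBAF, AcOH (1:1), THF, 0 °C → rt
Reagents that add atoms: none
Why: Fluoride desilylation; buffering with acetic acid keeps the medium too weakly basic for Kornblum–DeLaMare fragmentation at C3–H.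

Step 26
Reactants: 35 primary alcohol
Product: 37 target acid (2R)-2-[(3R,6R)-6-methyl-6-{2-[(4aR,8aS)-1,1,3,6-tetramethyl-1,4,4a,7,8,8a-hexahydronaphthalen-2-yl]ethyl}-1,2-dioxan-3-yl]propanoic acid, via aldehyde 36 (not isolated)
Conditions: TEMPO (0.2 equiv), PhI(OAc)2 (2.5 equiv), MeCN–pH 7 buffer, rt
Reagents that add atoms: water, O
Why: Oxoammonium (TEMPO/hypervalent iodine) oxidation through the aldehyde hydrate; the chlorine-free, nearly neutral medium should spare both alkenes and the peroxide and give no chance for C2 epimerisation or beta-elimination of the C3 peroxy oxygen.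

**Compound list**
1 | geranyl acetate | CC(C)=CCC/C(C)=C/COC(C)=O | starting material
2 | (2E)-3-methyl-6-oxohex-2-en-1-yl acetate | O=CCC/C(C)=C/COC(C)=O | intermediate
3 | (R)-4-benzyl-3-propionyl-1,3-oxazolidin-2-one | CCC(=O)N1[C@H](Cc2ccccc2)COC1=O | starting material
4 | Z-dibutylboron enolate of 3 | C/C=C(\OB(CCCC)CCCC)N1[C@H](Cc2ccccc2)COC1=O | intermediate
5 | (2R,3S) syn-aldol adduct | CC(=O)OC/C=C(\C)CC[C@H](O)[C@@H](C)C(=O)N1[C@H](Cc2ccccc2)COC1=O | intermediate
6 | (2S,3S) C1,C3-diol C8 acetate | CC(=O)OC/C=C(\C)CC[C@H](O)[C@@H](C)CO | intermediate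
7 | C1 TBS ether, C3 alcohol | CC(=O)OC/C=C(\C)CC[C@H](O)[C@@H](C)CO[Si](C)(C)C(C)(C)C | intermediate
8 | (3S) mesylate, C8 acetate | CC(=O)OC/C=C(\C)CC[C@H](OS(C)(=O)=O)[C@@H](C)CO[Si](C)(C)C(C)(C)C | intermediate
9 | (3S) mesylate, C8 allylic alcohol | OC/C=C(\C)CC[C@H](OS(C)(=O)=O)[C@@H](C)CO[Si](C)(C)C(C)(C)C | intermediate
10 | 2,3-dimethylbut-2-ene | CC(C)=C(C)C | starting material
11 | 2-methoxypropan-2-yl hydroperoxide | COC(C)(C)OO | intermediate
12 | (3R) peroxyketal allylic alcohol | OC/C=C(\C)CC[C@@H](OOC(C)(C)OC)[C@@H](C)CO[Si](C)(C)C(C)(C)C | intermediate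
13 | (6R,7R)-epoxy alcohol peroxyketal | OC[C@H]1O[C@]1(C)CC[C@@H](OOC(C)(C)OC)[C@@H](C)CO[Si](C)(C)C(C)(C)C | intermediate
14 | C3 hydroperoxy 6,7-epoxy alcohol (key-step precursor) | OC[C@H]1O[C@]1(C)CC[C@H]([C@@H](C)CO[Si](C)(C)C(C)(C)C)OO | intermediate
15 | 1,2-dioxane 7,8-diol (key-step product) | OC[C@@H](O)[C@]1(C)CC[C@H]([C@@H](C)CO[Si](C)(C)C(C)(C)C)OO1 | intermediate
16 | dioxane C7 aldehyde | O=C[C@]1(C)CC[C@H]([C@@H](C)CO[Si](C)(C)C(C)(C)C)OO1 | intermediate
17 | (S)-(−)-limonene | CC1=CC[C@@H](C(C)=C)CC1 | starting material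
18 | (1R,2R,4S)-2-bromo-1-methyl-4-(prop-1-en-2-yl)cyclohexan-1-ol | C[C@@]1(O)CC[C@H](C(C)=C)C[C@H]1Br | intermediate
19 | (1R,2S,4S)-limonene 1,2-oxide | C[C@@]12CC[C@H](C(C)=C)C[C@@H]1O2 | intermediate
20 | (1R,2R,4S)-1-methyl-2-(phenylselanyl)-4-(prop-1-en-2-yl)cyclohexan-1-ol | C[C@@]1(O)CC[C@H](C(C)=C)C[C@H]1[Se]c2ccccc2 | intermediate
21 | selenoxide of 20 | C[C@@]1(O)CC[C@H](C(C)=C)C[C@H]1[Se](=O)c2ccccc2 | intermediate
22 | (1R,4S)-1-methyl-4-(prop-1-en-2-yl)cyclohex-2-en-1-ol | C[C@@]1(O)CC[C@H](C(C)=C)C=C1 | intermediate
23 | ketene N,O-acetal of 22 | C=C(N(C)C)O[C@]1(C)CC[C@H](C(C)=C)C=C1 | intermediate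
24 | cis amide | CC1=C[C@@H](CC(=O)N(C)C)[C@@H](C(C)=C)CC1 | intermediate
25 | cis methyl ketone | CC1=C[C@@H](CC(C)=O)[C@@H](C(C)=C)CC1 | intermediate
26 | cis beta-keto ester | CC1=C[C@@H](CC(=O)CC(=O)OC)[C@@H](C(C)=C)CC1 | intermediate
27 | bicyclic beta-keto ester (C9 undefined) | CC1=C[C@H]2CC(=O)C(C(=O)OC)C(C)(C)[C@H]2CC1 | intermediate
28 | enol phosphate | CC1=C[C@H]2CC(OP(=O)(OCC)OCC)=C(C(=O)OC)C(C)(C)[C@H]2CC1 | intermediate
29 | tetrasubstituted enoate | CC1=C[C@H]2CC(C)=C(C(=O)OC)C(C)(C)[C@H]2CC1 | intermediate
30 | bicyclic allylic alcohol | CC1=C[C@H]2CC(C)=C(CO)C(C)(C)[C@H]2CC1 | intermediate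
31 | allylic phosphonium bromide | CC1=C[C@H]2CC(C)=C(C[P+](c3ccccc3)(c3ccccc3)c3ccccc3)C(C)(C)[C@H]2CC1.[Br-] | intermediate
32 | allylic ylide | CC1=C[C@H]2CC(C)=C(C=P(c3ccccc3)(c3ccccc3)c3ccccc3)C(C)(C)[C@H]2CC1 | intermediate
33 | (7E)-diene silyl ether | CC1=C[C@H]2CC(C)=C(/C=C/[C@]3(C)CC[C@H]([C@@H](C)CO[Si](C)(C)C(C)(C)C)OO3)C(C)(C)[C@H]2CC1 | intermediate
34 | C7–C8 saturated silyl ether | CC1=C[C@H]2CC(C)=C(CC[C@]3(C)CC[C@H]([C@@H](C)CO[Si](C)(C)C(C)(C)C)OO3)C(C)(C)[C@H]2CC1 | intermediate
35 | C1 primary alcohol | CC1=C[C@H]2CC(C)=C(CC[C@]3(C)CC[C@H]([C@@H](C)CO)OO3)C(C)(C)[C@H]2CC1 | intermediate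
36 | C1 aldehyde | CC1=C[C@H]2CC(C)=C(CC[C@]3(C)CC[C@H]([C@@H](C)C=O)OO3)C(C)(C)[C@H]2CC1 | intermediate
37 | CNP0122760.1 | CC1=C[C@H]2CC(C)=C(CC[C@]3(C)CC[C@H]([C@@H](C)C(=O)O)OO3)C(C)(C)[C@H]2CC1 | target

**Step count**
- Total: 26 steps, including the preparation of reagent 11.
- Longest linear sequence: 15 steps (1–6, 8–12, 23–26). The carbocycle branch contributes 10 steps before the union.

**Steps most likely to fail**

1. **Step 8.** Substitution at the secondary C3, next to the C2 branch, is slow. E2 elimination towards C2 or C4 and gradual decay of the peroxy anion may outrun it.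
 - Fallback, from 9 back to 15: the two C–O bonds of the ring are made in the opposite order, so that the difficult substitution becomes intramolecular.
 - Compound 9 is epoxidised as in step 9 to the (6R,7R)-epoxy alcohol mesylate F1.
 - Molybdenum-catalysed perhydrolysis with ethereal H2O2 opens F1 at tertiary C6 with inversion, giving the C6 hydroperoxy 7,8-diol mesylate F2.
 - Cs2CO3 in DMF then closes the ring by 6-exo-tet displacement of the C3 mesylate with inversion, which gives 15.
 - This path is taken only if the C3 hydroperoxide cannot be made.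

2. **Step 11.** Partial ionisation to a free C6 cation would erode the inversion. It could also open the way to hydride shift to a carbonyl compound, seven-endo attack, or acid loss of the silyl group.
 - Fallback, from 12 back to 16: the oxirane is replaced by an iodonium ion as the electrophile.
 - Compound 12 is unmasked as in step 10 to the C3 hydroperoxy allylic alcohol F3.
 - N-Iodosuccinimide in CH2Cl2 triggers a Markovnikov 6-exo iodoperoxidation to the C7-iodo dioxane alcohol F4.
 - K2CO3 in MeOH closes F4 to the dioxanyl 7,8-epoxide F5, and H5IO6 cleaves F5 to 16.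
 - C6 is then under substrate control only, so the C6 epimers would have to be separated at F4.

3. **Step 23.** Addition of the ylide, which is hindered by the gem-dimethyl and vinylic methyl groups, to a neopentyl-type aldehyde may be slow. That would give time for base-induced Kornblum–DeLaMare fragmentation at C3–H or fragmentation of a beta-peroxy alkoxide.
 - Fallback, from 30 (with 16) back to 33: a Julia–Kocienski olefination with a smaller, less basic carbanion and no phosphorus.
 - Mitsunobu reaction of 30 with 1-phenyl-1H-tetrazole-5-thiol gives the phenyltetrazolyl sulfide F6.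
 - Molybdate/H2O2 oxidation gives the phenyltetrazolyl sulfone F7.
 - Metalation with KHMDS at −78 °C and addition of 16 gives 33.

**Further compounds**
F1 | step 8 | (6R,7R)-epoxy alcohol C3 mesylate | OC[C@H]1O[C@]1(C)CC[C@H](OS(C)(=O)=O)[C@@H](C)CO[Si](C)(C)C(C)(C)C
F2 | step 8 | C6 hydroperoxy 7,8-diol C3 mesylate | OC[C@@H](O)[C@@](C)(OO)CC[C@H](OS(C)(=O)=O)[C@@H](C)CO[Si](C)(C)C(C)(C)C
F3 | step 11 | C3 hydroperoxy allylic alcohol | OC/C=C(\C)CC[C@H]([C@@H](C)CO[Si](C)(C)C(C)(C)C)OO
F4 | step 11 | C7-iodo dioxane alcohol | OC[C@@H](I)[C@]1(C)CC[C@H]([C@@H](C)CO[Si](C)(C)C(C)(C)C)OO1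
F5 | step 11 | dioxanyl 7,8-epoxide | C1O[C@@H]1[C@]2(C)CC[C@H]([C@@H](C)CO[Si](C)(C)C(C)(C)C)OO2
F6 | step 23 | phenyltetrazolyl sulfide | CC1=C[C@H]2CC(C)=C(CSc3nnnn3-c3ccccc3)C(C)(C)[C@H]2CC1
F7 | step 23 | phenyltetrazolyl sulfone | CC1=C[C@H]2CC(C)=C(CS(=O)(=O)c3nnnn3-c3ccccc3)C(C)(C)[C@H]2CC1
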